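## Retrosynthetic overview

1. Plagiochilin A ⇐ one-pot reduction/acetylation of a C15 aldehyde ⇐ lactol acetylation ⇐ hydroxyl-directed epoxidation of the C10=C14 alkene ⇐ lactol-enal formed by acid unmasking of a tris(dimethyl acetal).
2. Key disconnection C4–C5: visible-light radical conjugate addition of a masked malondialdehyde radical to a β-cyclopropyl enone; the terminating H-atom transfer sets C1.
3. That enone ⇐ α′-dimethoxymethylation and enone transposition of a cycloheptenone ⇐ seven-ring aldol of the keto aldehyde from ozonolysis of (+)-2-carene.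
4. Ring order: cyclopropane (bought) → cycloheptane → dihydropyran → epoxide.
5. Atom labels C1–C15 are the plagiochilin (2,3-secoaromadendrane) locants of the carbons they become. Carene C1→C7, C2→C8, C3→C10, 3-CH3→C9, C4→C1, C5→C5, C6→C6, C7→C11.

Assumption: (+)-2-carene and (E)-1,3,3-trimethoxyprop-1-ene are taken as commercial; ordinary reagents are not numbered.

## Route

**Step 1**
Reactants: 1, (+)-2-carene
Product: 2, (1S,3R)-2,2-dimethyl-3-(3-oxobutyl)cyclopropane-1-carbaldehyde (cis)
Conditions: O3, CH2Cl2/MeOH, −78 °C; Me2S
Reagents that add atoms: ozone, O=[O+][O-]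
Why: Ozonolysis of the trisubstituted alkene gives the C8 aldehyde and C10 methyl ketone; the cis-cyclopropane stereocenters C6/C7 are carried over untouched.

**Step 2**
Reactants: 2
Product: 3, (1S,7R)-8,8-dimethylbicyclo[5.1.0]oct-2-en-4-one
Conditions: LDA (1.1 equiv), THF, −78 → −40 °C, inverse addition, 0.01 M; then MsCl, Et3N; DBU, 0 °C → rt
Reagents that add atoms: none
Why: Kinetic deprotonation of the methyl ketone at CH3 (the cyclopropyl aldehyde is non-enolisable) forces the seven-membered intramolecular aldol (C9–C8), and mesylation/E1cB gives the enone; no new stereocenter.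

**Step 3**
Reactants: 3
Product: 4, (1S,7R)-5-(dimethoxymethyl)-8,8-dimethylbicyclo[5.1.0]oct-2-en-4-one (C5 epimers)
Conditions: LDA, TMSCl, THF, −78 °C; then HC(OMe)3, TMSOTf (10 mol%), CH2Cl2, −78 °C
Reagents that add atoms: trimethyl orthoformate, COC(OC)OC
Why: The kinetic cross-conjugated 2-silyloxydiene reacts with the dimethoxycarbenium ion at the α′ carbon (Mukaiyama-type acetal aldol), installing C2 on C1 at the aldehyde oxidation level; the C1 configuration is erased in step 4.

**Step 4**
Reactants: 4
Product: 5, (1R,7S)-3-(dimethoxymethyl)-8,8-dimethylbicyclo[5.1.0]octa-2,5-dien-4-one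
Conditions: LDA, THF, −78 °C; then PhS(Cl)=N-t-Bu, −78 °C
Reagents that add atoms: none
Why: Mukaiyama dehydrogenation; the only enolisable position is C1–H, and syn-elimination toward C5 (not toward the acetal carbon) gives the C1=C5 enone.

**Step 5**
Reactants: 5
Product: 6, (1R,7S)-3-(dimethoxymethyl)-8,8-dimethylbicyclo[5.1.0]oct-2-en-4-one
Conditions: [(Ph3P)CuH]6 (5 mol%), PhSiH3, toluene, 0 °C; aq. NH4F
Reagents that add atoms: none
Why: Copper hydride 1,4-reduction (Stryker) takes the α-unsubstituted C8=C9 enone in preference to the α-substituted C1=C5 enone, completing the enone transposition.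

**Step 6**
Reactants: 7, (E)-1,3,3-trimethoxyprop-1-ene
Product: 8, 2-bromo-1,1,3,3-tetramethoxypropane
Conditions: NBS, MeOH, 0 °C
Reagents that add atoms: N-bromosuccinimide, O=C1CCC(=O)N1Br; methanol, CO
Why: Bromo-methoxylation of the enol ether (Br at the β carbon, MeOH at the oxocarbenium carbon) gives the radical precursor.

**Step 7**
Reactants: 6 and 8 (2 equiv)
Product: 9, 3-(dimethoxymethyl)-8,8-dimethyl-2-(1,1,3,3-tetramethoxypropan-2-yl)bicyclo[5.1.0]octan-4-one; the two side chains are cis to each other and both anti to the CMe2 bridge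
Conditions: fac-Ir(ppy)3 (1 mol%), (TMS)3SiH (1.3 equiv, slow addition), K2HPO4, MeCN, 450 nm LEDs, 20 °C
Reagents that add atoms: none beyond 8 (H from (TMS)3SiH)
Why: Proposed new method: Giese-type radical conjugate addition in which silyl-radical bromine abstraction from 8 gives the nucleophilic 1,1,3,3-tetramethoxyprop-2-yl radical (a masked malondialdehyde unit), which adds to C5 of the enone anti to the endo-methyl of the cyclopropane; spin then sits only on the α-keto carbon C1, never on a cyclopropylcarbinyl carbon, and bulky (TMS)3SiH transfers H to C1 on the face opposite the new pseudoaxial C5 substituent, giving the 1,5-cis product, while the low-triplet-energy photocatalyst avoids sensitising the cyclopropyl enone; closest known reaction type is the photocatalytic silyl-radical halogen-atom-transfer Giese addition of secondary alkyl bromides to enones.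

**Step 8**
Reactants: 9
Product: 10, the 4-methylidene analogue of 9 (same configuration)
Conditions: Cp2TiMe2, toluene, 70 °C, dark
Reagents that add atoms: dimethyltitanocene, C[Ti](C)(C1C=CC=C1)C1C=CC=C1
Why: Petasis methylenation is non-basic, so the hindered, epimerisable α-branched ketone becomes the C10=C14 alkene without scrambling C1, and the acetals survive.

**Step 9**
Reactants: 10
Product: 11, cis-fused lactol enal: 2-hydroxy (anomers), C3=C4 enol ether, 4-CHO (C15), C10=C14
Conditions: AcOH/THF/H2O 3:1:1, 35 °C
Reagents that add atoms: water, O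
Why: Acetal hydrolysis releases a 2-substituted malondialdehyde, whose enol OH is the only stabilised enol (C10 is no longer a ketone); it closes onto the C2 aldehyde to give the dihydropyran lactol with C3=C4 (iridoid-type lactolisation), and C1/C5 are untouched.

**Step 10**
Reactants: 11
Product: 12, the 10,14-epoxide of 11 (epoxide O syn to C2, anti to the cyclopropane)
Conditions: VO(acac)2 (5 mol%), t-BuOOH, CH2Cl2, 0 °C
Reagents that add atoms: tert-butyl hydroperoxide, CC(C)(C)OO
Why: Homoallylic-hydroxyl-directed vanadium epoxidation delivers oxygen to the alkene face on the side of the C1–C2 bond, which is also the face away from the gem-dimethylcyclopropane, setting C10; the push-pull enol ether is inert.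

**Step 11**
Reactants: 12
Product: 13, 2-O-acetate of 12 (plagiochilin A with CHO in place of CH2OAc)
Conditions: Ac2O, pyridine, DMAP (cat.), CH2Cl2, 0 °C
Reagents that add atoms: acetic anhydride, CC(=O)OC(C)=O
Why: The equilibrating lactol is acylated as the anomer with OAc trans to the C1–C10 bond (the usual outcome for iridoid-type lactols), setting C2; mild base leaves the epoxide intact.

**Step 12**
Reactants: 13
Product: 14, plagiochilin A
Conditions: DIBAL-H (1.1 equiv), CH2Cl2, −78 °C; then Ac2O, pyridine, DMAP, −78 → 0 °C
Reagents that add atoms: acetic anhydride, CC(=O)OC(C)=O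
Why: 1,2-Reduction of the vinylogous formate aldehyde and in situ acylation of the aluminium alkoxide (reductive acetylation) give the allylic acetate; any anomeric acetate cleaved by DIBAL is re-acetylated in the same pot.

## Compound list

1 | (+)-2-carene, (1S,6R)-3,7,7-trimethylbicyclo[4.1.0]hept-2-ene | CC1=C[C@H]2[C@@H](CC1)C2(C)C | starting material
2 | (1S,3R)-2,2-dimethyl-3-(3-oxobutyl)cyclopropane-1-carbaldehyde | O=C[C@H]1[C@@H](CCC(C)=O)C1(C)C | intermediate
3 | (1S,7R)-8,8-dimethylbicyclo[5.1.0]oct-2-en-4-one | O=C1C=C[C@H]2[C@@H](CC1)C2(C)C | intermediate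
4 | (1S,7R)-5-(dimethoxymethyl)-8,8-dimethylbicyclo[5.1.0]oct-2-en-4-one (C5 epimers) | O=C1C=C[C@H]2[C@@H](CC1C(OC)OC)C2(C)C | intermediate
5 | (1R,7S)-3-(dimethoxymethyl)-8,8-dimethylbicyclo[5.1.0]octa-2,5-dien-4-one | O=C1C=C[C@H]2[C@@H](C=C1C(OC)OC)C2(C)C | intermediate
6 | (1R,7S)-3-(dimethoxymethyl)-8,8-dimethylbicyclo[5.1.0]oct-2-en-4-one | O=C1CC[C@H]2[C@@H](C=C1C(OC)OC)C2(C)C | intermediate
7 | (E)-1,3,3-trimethoxyprop-1-ene | CO/C=C/C(OC)OC | starting material
8 | 2-bromo-1,1,3,3-tetramethoxypropane | COC(OC)C(Br)C(OC)OC | intermediate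
9 | 3-(dimethoxymethyl)-8,8-dimethyl-2-(1,1,3,3-tetramethoxypropan-2-yl)bicyclo[5.1.0]octan-4-one, side chains cis and anti to CMe2 | COC(OC)[C@@H]2[C@H](C(C(OC)OC)C(OC)OC)[C@@H]1[C@H](CCC2=O)C1(C)C | intermediate
10 | 4-methylidene analogue of 9 | COC(OC)[C@@H]2[C@H](C(C(OC)OC)C(OC)OC)[C@@H]1[C@H](CCC2=C)C1(C)C | intermediate
11 | lactol enal (2-OH anomers, 4-CHO, C10=C14; H-1/H-5 cis, syn to the cyclopropane) | O=CC1=COC(O)[C@@H]2[C@H]1[C@@H]1[C@H](CCC2=C)C1(C)C | intermediate
12 | 10,14-epoxide of 11 | O=CC1=COC(O)[C@@H]2[C@H]1[C@@H]1[C@H](CC[C@@]23CO3)C1(C)C | intermediate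
13 | 2-O-acetyl-15-oxo precursor (CHO in place of CH2OAc) | O=CC1=CO[C@H](OC(C)=O)[C@@H]2[C@H]1[C@@H]1[C@H](CC[C@@]23CO3)C1(C)C | intermediate
14 | plagiochilin A | CC(=O)OCC1=CO[C@H](OC(C)=O)[C@@H]2[C@H]1[C@@H]1[C@H](CC[C@@]23CO3)C1(C)C | target

## Step count and risks

Total steps: 12. Longest linear sequence: 11 (steps 1–5, 7–12).

Steps most likely to fail:

1. **Step 7 (proposed new radical conjugate addition).** The bulky, inductively deactivated radical may be reduced by the silane before it adds, and the cis H-transfer selectivity is unproven. Fallback (known chemistry): Mukaiyama–Michael addition of the silyl ketene acetal of methyl 3,3-dimethoxypropanoate to 6 (TBSOTf, −78 °C) with kinetic protonation of the silyl enol ether. C15 then arrives as CO2Me, and step 12 uses excess DIBAL-H.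

2. **Step 2 (kinetic seven-ring aldol).** Five-ring closure through the internal enolate, or LDA attack on the aldehyde, may compete. Fallback: build the ring by ring-closing metathesis instead: Wittig methylenation of the aldehyde, Eschenmoser α-methylenation of the methyl ketone to the vinyl ketone, then Grubbs II to give 3.

3. **Step 10 (lactol-directed epoxidation).** The lactol may be oxidised or may direct poorly.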